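**Retrosynthetic overview**
1. Gardenin E (8) ⇐ dibromide 6: the two ring-B hydroxyls come last, from two aryl C–Br → C–OH exchanges.
2. 6 ⇐ flavone 4: the 5-OH comes from ketone-directed oxygenation of the only C–H left on ring A.
3. 4 ⇐ β-diketone 3: the pyranone ring (the only ring built) is closed through the O1–C8a bond by a dehydrogenative C–H/O–H coupling, which is the new step.
4. 3 ⇐ 1 + 2 by a crossed Claisen condensation; rings A and B are bought with their methoxy groups in place.

Assumption: Gardenin E has no stereocentre and no stereogenic double bond, so the SMILES defines a single achiral compound and no stereocontrol is needed; 1 and 2 are taken as catalogue compounds (2 is otherwise one esterification from commercial 3,5-dibromo-4-methoxybenzoic acid).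

**Route**

Step 1
Reactants: 1 1-(3,4,5-trimethoxyphenyl)ethan-1-one; 2 methyl 3,5-dibromo-4-methoxybenzoate
Product: 3 1-(3,5-dibromo-4-methoxyphenyl)-3-(3,4,5-trimethoxyphenyl)propane-1,3-dione
Conditions: NaH (2.5 equiv), 2 (1.2 equiv), THF, 65 °C; then 1 M HCl
Reagents that add atoms: none
Why: Crossed Claisen condensation of the methyl-ketone enolate with a non-enolisable aryl ester, driven to completion by irreversible formation of the stabilised diketonate; the aryl bromides and methyl ethers are inert to NaH.

Step 2
Reactants: 3 1-(3,5-dibromo-4-methoxyphenyl)-3-(3,4,5-trimethoxyphenyl)propane-1,3-dione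
Product: 4 2-(3,5-dibromo-4-methoxyphenyl)-6,7,8-trimethoxy-4H-chromen-4-one
Conditions: undivided cell, graphite anode, Pt cathode, constant current 4 mA cm–2 (about 2.3 F mol–1), nBu4NPF6 (0.1 M), 1,1,1,3,3,3-hexafluoropropan-2-ol (HFIP)/CH2Cl2 (1:4), argon, 25 °C
Reagents that add atoms: none
Why: Proposed new method: anodic dehydrogenative C–H/O–H cyclisation, in which one-electron oxidation of the electron-rich trimethoxyaryl–enol π-system gives a radical cation (stabilised by HFIP, which also loosens the enol hydrogen bond), the oxygen on the carbon that carries ring B closes a six-membered ring onto the ortho carbon of ring A (para to a methoxy group; the two ortho sites are equivalent, carbon attack would need a four-membered ring, and the dibromoaryl ring B is too electron-poor and hindered to be attacked by the other oxygen), and a second oxidation with loss of two protons (reduced to H2 at the cathode) gives the aromatic chromone via its 4-hydroxybenzopyrylium form; the closest known reaction types are the anodic or photoredox dehydrogenative lactonisation of biaryl-2-carboxylic acids to benzocoumarins and the oxidative cyclisation of electron-rich α-aryl ketones to benzofurans, neither shown for a β-diketone enol closing to a pyranone.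

Step 3
Reactants: 4 2-(3,5-dibromo-4-methoxyphenyl)-6,7,8-trimethoxy-4H-chromen-4-one
Product: 6 2-(3,5-dibromo-4-methoxyphenyl)-5-hydroxy-6,7,8-trimethoxy-4H-chromen-4-one, via aryl trifluoroacetate 5 (not isolated)
Conditions: [RuCl2(p-cymene)]2 (5 mol%), PhI(OCOCF3)2 (2 equiv), TFA/TFAA (3:1), 80 °C; then H2O/THF, 25 °C
Reagents that add atoms: [bis(trifluoroacetoxy)iodo]benzene, FC(F)(F)C(=O)OI(OC(=O)C(F)(F)F)c1ccccc1
Why: Ketone-directed ruthenium-catalysed ortho C–H oxygenation, a reaction type known for C5 of flavones: the C4 carbonyl guides carboxylate-assisted ruthenation to C5 through a five-membered metallacycle, the hypervalent iodine oxidant triggers C–O reductive elimination to the trifluoroacetate (which shields the new phenol from over-oxidation), and water cleaves the ester; C5 is the only C–H on ring A and ring B is deactivated by its bromines.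

Step 4
Reactants: 6 2-(3,5-dibromo-4-methoxyphenyl)-5-hydroxy-6,7,8-trimethoxy-4H-chromen-4-one
Product: 8 Gardenin E, via bromophenol 7 (not isolated)
Conditions: Pd2(dba)3 (2 mol%), tBuBrettPhos (8 mol%), KOH (6 equiv), 1,4-dioxane/H2O (1:1), argon, 80 °C; then 1 M HCl
Reagents that add atoms: potassium hydroxide, [K+].[OH-]
Why: Buchwald-type palladium-catalysed hydroxylation of aryl bromides (oxidative addition to zerovalent palladium, bromide/hydroxide exchange, C–O reductive elimination from the bulky biarylphosphine complex) runs twice on ring B; the methyl ethers are untouched, the 5-OH is only deprotonated, and any reversible hydroxide opening of the pyranone recloses to the same flavone on acidification because the opened ring A is symmetric.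

**Compound list**
1 | 1-(3,4,5-trimethoxyphenyl)ethan-1-one | CC(=O)c1cc(OC)c(OC)c(OC)c1 | starting material
2 | methyl 3,5-dibromo-4-methoxybenzoate | COC(=O)c1cc(Br)c(OC)c(Br)c1 | starting material
3 | 1-(3,5-dibromo-4-methoxyphenyl)-3-(3,4,5-trimethoxyphenyl)propane-1,3-dione (mainly enol in solution) | COc1c(Br)cc(cc1Br)C(=O)CC(=O)c1cc(OC)c(OC)c(OC)c1 | intermediate
4 | 2-(3,5-dibromo-4-methoxyphenyl)-6,7,8-trimethoxy-4H-chromen-4-one | COc1c(Br)cc(-c2cc(=O)c3cc(OC)c(OC)c(OC)c3o2)cc1Br | intermediate
5 | 2-(3,5-dibromo-4-methoxyphenyl)-6,7,8-trimethoxy-4-oxo-4H-chromen-5-yl trifluoroacetate (formed in the flask, not isolated) | COc1c(Br)cc(-c2cc(=O)c3c(OC(=O)C(F)(F)F)c(OC)c(OC)c(OC)c3o2)cc1Br | intermediate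
6 | 2-(3,5-dibromo-4-methoxyphenyl)-5-hydroxy-6,7,8-trimethoxy-4H-chromen-4-one | COc1c(Br)cc(-c2cc(=O)c3c(O)c(OC)c(OC)c(OC)c3o2)cc1Br | intermediate
7 | 2-(3-bromo-5-hydroxy-4-methoxyphenyl)-5-hydroxy-6,7,8-trimethoxy-4H-chromen-4-one (formed in the flask, not isolated) | COc1c(O)cc(-c2cc(=O)c3c(O)c(OC)c(OC)c(OC)c3o2)cc1Br | intermediate
8 | Gardenin E, 5-hydroxy-2-(3,5-dihydroxy-4-methoxyphenyl)-6,7,8-trimethoxy-4H-chromen-4-one | COc1c(O)cc(-c2cc(=O)c3c(O)c(OC)c(OC)c(OC)c3o2)cc1O | target

**Totals and risks**
Total step count: 4. Longest linear sequence: 4 steps (from 1 or 2).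

Steps most likely to fail:

Step 2 (the proposed new cyclisation). The risks are oxidation at the central carbon of the diketone (dimerisation) and further oxidation of 4. The fallback uses known chemistry and sets out from 1. Ring bromination ortho to the acetyl group (NBS, MeCN, 25 °C) gives 1-(2-bromo-3,4,5-trimethoxyphenyl)ethan-1-one F1. Claisen condensation of this with 2 under the step 1 conditions gives 1-(2-bromo-3,4,5-trimethoxyphenyl)-3-(3,5-dibromo-4-methoxyphenyl)propane-1,3-dione F2. Copper-catalysed intramolecular O-arylation of its enolate (CuI 10 mol%, K2CO3, DMF, 110 °C) then closes the pyranone; the ortho-carbonyl bromide reacts far faster than the ring-B bromides because the closure is intramolecular. The fallback comes back to the route at 4.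

Step 3. The C5–H is flanked by the 6-methoxy group, and the iodane may oxidise the electron-rich ring A without direction. The fallback sets out from 4 and replaces C–H oxidation by halogenation and cross-coupling. Electrophilic bromination (NBS, DMF, 25 °C) at the only free position of ring A, para to the 8-methoxy group, gives 5-bromo-2-(3,5-dibromo-4-methoxyphenyl)-6,7,8-trimethoxy-4H-chromen-4-one F3. This is put under the step 4 conditions with 9 equiv of KOH. The peri bromide, activated by the neighbouring carbonyl, should exchange first, so the fallback comes back to the route at 6, formed in the flask, and the same pot carries on through 7 to 8.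

Step 4. The risks are hydroxide attack on the pyranone, protodebromination and a stalled second exchange on the now electron-rich ring. The fallback sets out from 6 and avoids hydroxide at high temperature. Miyaura borylation (B2pin2, Pd(dppf)Cl2, KOAc, 1,4-dioxane, 90 °C) gives 5-hydroxy-6,7,8-trimethoxy-2-[4-methoxy-3,5-bis(4,4,5,5-tetramethyl-1,3,2-dioxaborolan-2-yl)phenyl]-4H-chromen-4-one F4. Mild oxidation of both C–B bonds (NaBO3·4H2O, THF/H2O, 25 °C) brings it back to the route at 8.

**Further compounds**
F1 | step 2 | 1-(2-bromo-3,4,5-trimethoxyphenyl)ethan-1-one | CC(=O)c1cc(OC)c(OC)c(OC)c1Br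
F2 | step 2 | 1-(2-bromo-3,4,5-trimethoxyphenyl)-3-(3,5-dibromo-4-methoxyphenyl)propane-1,3-dione | COc1c(Br)cc(cc1Br)C(=O)CC(=O)c1cc(OC)c(OC)c(OC)c1Br
F3 | step 3 | 5-bromo-2-(3,5-dibromo-4-methoxyphenyl)-6,7,8-trimethoxy-4H-chromen-4-one | COc1c(Br)cc(-c2cc(=O)c3c(Br)c(OC)c(OC)c(OC)c3o2)cc1Br
F4 | step 4 | 5-hydroxy-6,7,8-trimethoxy-2-[4-methoxy-3,5-bis(4,4,5,5-tetramethyl-1,3,2-dioxaborolan-2-yl)phenyl]-4H-chromen-4-one | COc1c(B2OC(C)(C)C(C)(C)O2)cc(-c2cc(=O)c3c(O)c(OC)c(OC)c(OC)c3o2)cc1B1OC(C)(C)C(C)(C)O1
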